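## The problem

Cathayanon H (15) is a 2,3-trans dihydroflavonol. A phloroglucinol-type ring A is fused to the oxygen heterocycle ring C (O1, C2, C3, C4, C4a, C8a), and C2 carries ring B, a phenol flanked by two prenyl groups. Rings A and B are each close to a commodity chemical (6 and 1), so the synthesis is in essence the construction of ring C between them: the O1–C2 bond, the C2–C3 bond and the C3 hydroxyl. The two adjacent stereocentres, C2 (R, benzylic, on O1) and C3 (R, the carbinol next to the C4 ketone), are trans. Because C3 is enolisable, a C2 centre set first can direct C3 kinetically (its aryl group blocks one face of the C3 enolate) and thermodynamically (trans is the diequatorial isomer), so only C2 needs absolute control. The molecule tolerates little: the prenyl alkenes rule out hydrogenolysis, strong electrophilic oxidants and strong acid (which also cyclises a prenyl group onto the 4'-hydroxyl). Base opens the β-aryloxy ketone of ring C to the chalcone and erases C2, and the α-ketol epimerises and oxidises to the flavonol in basic air. The feature that opens the route is that C2 is both benzylic and bound to O1. A benzyl aryl ether of ring A already contains O1–C2 and offers two activated, enantiotopic C–H bonds six atoms (C3, C4, C4a, C8a, O1, C2) from a carbene on C3, while the five-atom position that carbenes normally prefer is the ether oxygen itself.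

## Retrosynthesis

**15 to 14 (three O–Si bonds).** The three phenols are masked as tert-butyldimethylsilyl (TBS) ethers in 14. Silyl ethers are preferred to benzyl ethers (hydrogenolysis would reduce the prenyl groups), to methyl ethers (boron tribromide) and to acetals (acid, and activated C–H bonds that would mislead the carbene). The forward step needs only buffered fluoride, which the ketol and the prenyl groups should survive.

**14 to 12 (C3–O bond).** Removing the C3 hydroxyl leaves the flavanone 12 with C2 as its only stereocentre. The oxygen cannot be carried through the carbene step, because the carbene carbon itself becomes C3, so it is introduced afterwards. The forward reaction is a low-temperature enolisation to the potassium enolate 13 and oxygen transfer from an N-sulfonyloxaziridine, anti to the C2 aryl group. That oxidant is chosen because, unlike peracids or dioxiranes, it leaves the prenyl alkenes alone.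

**12 to 11 (C2–C3 bond, ring C).** This is the strategic cut. Cutting O1–C2 instead leads to a chalcone, whose oxa-Michael closure is reversible and hard to render enantioselective. Cutting C2–aryl leads to a chromone and a ring B organometallic that would first have to be made. Cutting C2–C3 turns the stereocentre into the prochiral methylene of a benzyl ether and the other terminus into a diazoketone. The precursor 11 is acyclic in ring C and achiral, and one catalytic step makes the C–C bond, the ring and the stereocentre. The forward reaction must insert into C–H (not form an oxonium ylide), must distinguish the two enantiotopic hydrogens, and must ignore two prenyl alkenes and three silyl ethers.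

**11 to 8 (C=N2).** The diazo group is traced to the methyl group of acetophenone 8 by detrifluoroacetylative diazo transfer through enolate 9 and diketone 10. The alternative, acylating diazomethane with a 2,6-dioxygenated benzoyl chloride, would need a hindered, decarboxylation-prone acid and would abandon the commercial acetophenone. The forward reaction asks only for a kinetic enolate and a sulfonyl azide.

**8 to 7 + 5 (O1–CH2 bond).** This is the convergent cut: it separates ring A (phenol 7) from ring B (benzylic alcohol 5) at the ether that later becomes O1–C2. A Mitsunobu reaction is preferred to a carbonate-mediated alkylation because the aryl silyl ethers are base-labile and a para-silyloxybenzyl bromide is an unstable electrophile.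

**7 to 6, and 5 to 4 to 3 to 1 + 2.** Phenol 7 is the bis-silyl ether of 2,4,6-trihydroxyacetophenone (6); the third hydroxyl is differentiated by its hydrogen bond to the acetyl group. Alcohol 5 comes from aldehyde 4 by reduction, 4 from phenol 3 by silylation, and 3 from 4-hydroxybenzaldehyde (1) and prenyl bromide (2) by twofold ortho C-prenylation. This last cut removes both prenyl groups in one operation, at the price of modest selectivity.

## Roads not taken

**Alternative 1: anodic closure of O1–C2 on a chiral-pool ketol.** The cut is O1–C2. C3 is imported from D-tyrosine A2 as an (R)-α-hydroxy acid, which is dibrominated and joined to ring A to give the open-chain ketol A3. In the key step, two-electron oxidation of the 2,6-dibromophenol of A3 at a carbon anode gives the para-quinone methide A4. An ortho hydroxyl of ring A then adds to the methide carbon, closing ring C trans to the C3 hydroxyl and giving the dibromo dihydroflavonol A1.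

- Merits: C3 comes from the chiral pool and directs C2. No protecting group, strong base or enolate oxidation is needed. The whole dihydroflavonol core is reached in very few steps.
- Weak points: A1 has bromine where the target has prenyl. Both prenyl groups must then be installed by twofold cross-coupling at hindered ortho-bromophenol positions of an unprotected, base- and air-sensitive tetrahydroxy ketol, and linear-versus-branched selectivity of the prenyl–metal partner has to be won twice. The anode must also oxidise ring B in the presence of an electron-rich ring A and a ketol, and the acylation that makes A3 must not racemise the α-carbon.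
- Comparison: this road is shorter than the chosen one and solves C3 more elegantly. The chosen plan sets against it that the prenyl groups are present from step 1, so the finished core only undergoes a buffered desilylation, and that its key step belongs to a known reaction class, whereas the late double prenylation of A1 has no close counterpart.

**Alternative 2: ring B built from a ketone and a triformyl unit.** The cut is C2'–C3' and C5'–C6' of ring B. Under hydroxide or alkoxide, the two α-methylene groups of the symmetric ketone A6 condense with two formyl groups of triformylmethane A7. The ring closes and tautomerises to 4-hydroxy-3,5-diprenylbenzaldehyde A5, which is identical with 3.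

- Merits: the prenyl groups sit exactly where the ketone α-carbons were, so there is no O-alkylation and no mono/di mixture.
- Weak points: neither A6 nor A7 is a bulk chemical and both would have to be prepared, A7 being a sensitive tricarbonyl compound. The step also spends the strategic effort on the easy part of the molecule: it makes no stereocentre and does not touch ring C, so it must be combined with another plan for the core.
- Comparison: for making 3 alone, this road is probably cleaner than step 1 of the chosen route, which is expected to be its least efficient step. The chosen route sets against it a single operation from two commodity chemicals. Because A5 is 3, this chemistry also remains open as a second supply of 3 with nothing downstream changed.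

**Alternative 3: ring A folded from a chain on a chiral dihydropyranone.** The cut is C4a–C5. The dihydropyranone A9 already carries the C2 aryl group, the C3 oxygen (as a methoxymethyl ether) and a keto ester chain on C8a. Base converts the chain into its polyanion, C4a attacks the ester carbon, and ring A closes and aromatises to the bis(methoxymethyl) ether A8, one deprotection from 15.

- Merits: both stereocentres are set in an aliphatic heterocycle before any phenol exists. No oxidation is carried out in the presence of prenyl groups, and the 5- and 7-hydroxyls appear unprotected.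
- Weak points: the polyanion conditions act on a ring in which C3–H is α to the C4 ketone and β to O1, so epimerisation and β-elimination (opening of ring C) compete with the Claisen-type closure. A9 needs a long asymmetric synthesis to rebuild an aromatic ring that is commercial as 6. The final acetal cleavage needs acid next to two prenyl groups and a freed 4'-phenol.
- Comparison: this road is better than the chosen one in avoiding the late enolate hydroxylation. The chosen plan sets against it a much shorter path, a purchased ring A and a catalytic, late creation of chirality.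

Key step: step 7

Assumption: the sense of induction of Rh2(PTTL)4 (dirhodium tetrakis[N-phthaloyl-tert-leucinate]) at C2 cannot be predicted with confidence, so the route is written for the catalyst enantiomer that a pilot run shows to deliver the 2S flavanone 12.

## Route

Step 1
Reactants: 1 4-hydroxybenzaldehyde; 2 prenyl bromide (1-bromo-3-methylbut-2-ene)
Product: 3 4-hydroxy-3,5-bis(3-methylbut-2-en-1-yl)benzaldehyde
Conditions: 2 (2.5 equiv), aq. KOH, 0 °C to rt
Reagents that add atoms: prenyl bromide (2), CC(C)=CCBr
Why: Ortho C-alkylation of an ambident phenoxide in water, where hydrogen bonding to the oxygen favours attack by the ring carbons; the para position is blocked by the formyl group and SN2 attack at the primary allylic carbon gives the linear prenyl group. The twofold C-prenylation of this phenol is a known but modest reaction, and mono-prenylated material is resubmitted.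

Step 2
Reactants: 3 4-hydroxy-3,5-bis(3-methylbut-2-en-1-yl)benzaldehyde
Product: 4 4-(tert-butyldimethylsilyloxy)-3,5-bis(3-methylbut-2-en-1-yl)benzaldehyde
Conditions: TBSCl, imidazole, DMF, rt to 40 °C
Reagents that add atoms: tert-butyldimethylsilyl chloride, CC(C)(C)[Si](C)(C)Cl
Why: Imidazole-mediated silylation of a phenol; the 4-formylphenol is acidic enough to react despite the two flanking groups, which afterwards shield the silyl ether.

Step 3
Reactants: 4 4-(tert-butyldimethylsilyloxy)-3,5-bis(3-methylbut-2-en-1-yl)benzaldehyde
Product: 5 [4-(tert-butyldimethylsilyloxy)-3,5-bis(3-methylbut-2-en-1-yl)phenyl]methanol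
Conditions: NaBH4, EtOH–THF, 0 °C
Reagents that add atoms: none
Why: Borohydride reduction of an aromatic aldehyde; the hindered aryl silyl ether and the isolated trisubstituted alkenes are inert to NaBH4 at 0 °C.

Step 4
Reactants: 6 2,4,6-trihydroxyacetophenone
Product: 7 1-[2,4-bis(tert-butyldimethylsilyloxy)-6-hydroxyphenyl]ethan-1-one
Conditions: TBSCl (2.1 equiv), imidazole, DMF, 0 °C to rt
Reagents that add atoms: tert-butyldimethylsilyl chloride, CC(C)(C)[Si](C)(C)Cl
Why: Selective silylation: the 4-hydroxyl and one of the two equivalent ortho hydroxyls react, after which the last hydroxyl is held in a strong hydrogen bond to the acetyl oxygen and resists a third silylation.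

Step 5
Reactants: 7 1-[2,4-bis(tert-butyldimethylsilyloxy)-6-hydroxyphenyl]ethan-1-one; 5 [4-(tert-butyldimethylsilyloxy)-3,5-bis(3-methylbut-2-en-1-yl)phenyl]methanol
Product: 8 1-{2,4-bis(tert-butyldimethylsilyloxy)-6-[4-(tert-butyldimethylsilyloxy)-3,5-bis(3-methylbut-2-en-1-yl)benzyloxy]phenyl}ethan-1-one
Conditions: PPh3, DIAD, THF, 0 °C to rt
Reagents that add atoms: none
Why: Mitsunobu etherification: the chelated phenol of 7 is acidic enough to protonate the betaine and displaces the oxyphosphonium of the primary benzylic alcohol 5. The neutral conditions spare the base-labile aryl silyl ethers, which a carbonate-mediated alkylation would endanger.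

Step 6
Reactants: 8 1-{2,4-bis(tert-butyldimethylsilyloxy)-6-[4-(tert-butyldimethylsilyloxy)-3,5-bis(3-methylbut-2-en-1-yl)benzyloxy]phenyl}ethan-1-one
Product: 11 2-diazo-1-{2,4-bis(tert-butyldimethylsilyloxy)-6-[4-(tert-butyldimethylsilyloxy)-3,5-bis(3-methylbut-2-en-1-yl)benzyloxy]phenyl}ethan-1-one, via lithium enolate 9 (not isolated), via trifluoroacetyl diketone 10 (not isolated)
Conditions: LiN(SiMe3)2, THF, −78 °C; CF3CO2CH2CF3, −78 °C; cold dil. HCl work-up; then MsN3, Et3N, H2O (1 equiv), MeCN, rt
Reagents that add atoms: methanesulfonyl azide, CS(=O)(=O)N=[N+]=[N-] (both diazo nitrogens); 2,2,2-trifluoroethyl trifluoroacetate, O=C(OCC(F)(F)F)C(F)(F)F (trifluoroacetyl group of 10 only, lost again before 11)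
Why: Detrifluoroacetylative (Regitz-type) diazo transfer: the kinetic enolate 9 is C-acylated to the activated diketone 10, whose enolate adds to the sulfonyl azide; fragmentation expels the trifluoroacetyl group as the N-acylsulfonamide and leaves the diazo group on the former methyl carbon. The transient activation is needed because a simple methyl ketone does not accept a diazo group directly.

Step 7
Reactants: 11 2-diazo-1-{2,4-bis(tert-butyldimethylsilyloxy)-6-[4-(tert-butyldimethylsilyloxy)-3,5-bis(3-methylbut-2-en-1-yl)benzyloxy]phenyl}ethan-1-one
Product: 12 (2S)-5,7-bis(tert-butyldimethylsilyloxy)-2-[4-(tert-butyldimethylsilyloxy)-3,5-bis(3-methylbut-2-en-1-yl)phenyl]chroman-4-one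
Conditions: Rh2(PTTL)4 (1 mol %, whichever enantiomer gives 12), CH2Cl2, 0 °C, slow addition of 11 at high dilution
Reagents that add atoms: none
Why: The diazo carbon of 11 attacks the dirhodium tetracarboxylate and N2 is lost, giving an electrophilic rhodium carbene centred on C3. The carbene inserts into one benzylic C–H bond of the OCH2Ar group through a three-centre, hydride-transfer-like transition state in which the positive charge building up at C2 is stabilised by the O1 lone pair and by the para-silyloxy ring B; C2–C3 forms, the hydrogen ends on C3 and the catalyst is released. The closest known reaction type is the dirhodium carboxylate catalysed enantioselective C–H insertion of ortho-alkoxyaryl diazoketones to 2-substituted chroman-4-ones. Ring C closes in a 1,6-insertion mode (C3, C4, C4a, C8a, O1, C2), the usually preferred five-membered mode being excluded because the fifth atom is the ether oxygen. The new stereocentre C2 is set by the catalyst alone: the phthalimido walls of the tert-leucinate ligands present one of the two enantiotopic hydrogens to the carbene, and the substrate has no other stereocentre. The step needs chemoselectivity for C–H insertion over oxonium ylide formation at O1 with [1,2]-benzyl shift (Stevens rearrangement), over attack at the ortho silyl ether oxygen, over cyclopropanation of the prenyl alkenes and over addition to ring B. The substrate secures this because both ortho oxygens are conjugated to the acyl-bearing ring A and are poor ylide donors, the silyl groups offer no activated C–H bond within six atoms, and the prenyl alkenes and ring B reach the carbene only through medium or large rings; the carboxylate ligand set and slow addition suppress the remaining ylide and bimolecular pathways.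

Step 8
Reactants: 12 (2S)-5,7-bis(tert-butyldimethylsilyloxy)-2-[4-(tert-butyldimethylsilyloxy)-3,5-bis(3-methylbut-2-en-1-yl)phenyl]chroman-4-one
Product: 14 (2R,3R)-5,7-bis(tert-butyldimethylsilyloxy)-2-[4-(tert-butyldimethylsilyloxy)-3,5-bis(3-methylbut-2-en-1-yl)phenyl]-3-hydroxychroman-4-one, via potassium enolate 13 (not isolated)
Conditions: KN(SiMe3)2, THF, −78 °C; 3-phenyl-2-(phenylsulfonyl)oxaziridine, −78 °C; AcOH quench at −78 °C
Reagents that add atoms: 3-phenyl-2-(phenylsulfonyl)oxaziridine, O=S(=O)(c1ccccc1)N1OC1c1ccccc1
Why: Davis oxidation of a ketone enolate: in the kinetic enolate 13 the C2–O1 bond lies near the nodal plane of the enolate π system, so β-elimination to the chalcone should be slow at −78 °C. The oxaziridine transfers oxygen to C3 on the face opposite the C2 aryl group, giving the 2,3-trans (2R,3R) ketol, which is also the more stable diequatorial isomer. The oxaziridine does not epoxidise the prenyl alkenes at this temperature.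

Step 9
Reactants: 14 (2R,3R)-5,7-bis(tert-butyldimethylsilyloxy)-2-[4-(tert-butyldimethylsilyloxy)-3,5-bis(3-methylbut-2-en-1-yl)phenyl]-3-hydroxychroman-4-one
Product: 15 cathayanon H, (2R,3R)-3,5,7-trihydroxy-2-[4-hydroxy-3,5-bis(3-methylbut-2-en-1-yl)phenyl]chroman-4-one
Conditions: Bu4NF–AcOH (1:1, 3.5 equiv), THF, 0 °C
Reagents that add atoms: none
Why: Fluoride cleavage of three aryl silyl ethers; buffering with acetic acid keeps the medium near neutral, so the ketol should be neither epimerised, ring-opened nor oxidised to the flavonol, and no strong acid is present that could cyclise a prenyl group onto the 4'-hydroxyl.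

## Compound list

1 | 4-hydroxybenzaldehyde | O=Cc1ccc(O)cc1 | starting material
2 | prenyl bromide (1-bromo-3-methylbut-2-ene) | CC(C)=CCBr | starting material
3 | 4-hydroxy-3,5-bis(3-methylbut-2-en-1-yl)benzaldehyde | O=Cc1cc(CC=C(C)C)c(O)c(CC=C(C)C)c1 | intermediate
4 | 4-(tert-butyldimethylsilyloxy)-3,5-bis(3-methylbut-2-en-1-yl)benzaldehyde | O=Cc1cc(CC=C(C)C)c(O[Si](C)(C)C(C)(C)C)c(CC=C(C)C)c1 | intermediate
5 | [4-(tert-butyldimethylsilyloxy)-3,5-bis(3-methylbut-2-en-1-yl)phenyl]methanol | OCc1cc(CC=C(C)C)c(O[Si](C)(C)C(C)(C)C)c(CC=C(C)C)c1 | intermediate
6 | 2,4,6-trihydroxyacetophenone | CC(=O)c1c(O)cc(O)cc1O | starting material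
7 | 1-[2,4-bis(tert-butyldimethylsilyloxy)-6-hydroxyphenyl]ethan-1-one | CC(=O)c1c(O)cc(O[Si](C)(C)C(C)(C)C)cc1O[Si](C)(C)C(C)(C)C | intermediate
8 | 1-{2,4-bis(tert-butyldimethylsilyloxy)-6-[4-(tert-butyldimethylsilyloxy)-3,5-bis(3-methylbut-2-en-1-yl)benzyloxy]phenyl}ethan-1-one | CC(=O)c1c(O[Si](C)(C)C(C)(C)C)cc(O[Si](C)(C)C(C)(C)C)cc1OCc1cc(CC=C(C)C)c(O[Si](C)(C)C(C)(C)C)c(CC=C(C)C)c1 | intermediate
9 | lithium enolate of 8 (lithium 1-arylethen-1-olate) | [Li+].[O-]C(=C)c1c(O[Si](C)(C)C(C)(C)C)cc(O[Si](C)(C)C(C)(C)C)cc1OCc1cc(CC=C(C)C)c(O[Si](C)(C)C(C)(C)C)c(CC=C(C)C)c1 | intermediate (not isolated)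
10 | 4,4,4-trifluoro-1-{2,4-bis(tert-butyldimethylsilyloxy)-6-[4-(tert-butyldimethylsilyloxy)-3,5-bis(3-methylbut-2-en-1-yl)benzyloxy]phenyl}butane-1,3-dione | O=C(CC(=O)C(F)(F)F)c1c(O[Si](C)(C)C(C)(C)C)cc(O[Si](C)(C)C(C)(C)C)cc1OCc1cc(CC=C(C)C)c(O[Si](C)(C)C(C)(C)C)c(CC=C(C)C)c1 | intermediate (not isolated)
11 | 2-diazo-1-{2,4-bis(tert-butyldimethylsilyloxy)-6-[4-(tert-butyldimethylsilyloxy)-3,5-bis(3-methylbut-2-en-1-yl)benzyloxy]phenyl}ethan-1-one | [N-]=[N+]=CC(=O)c1c(O[Si](C)(C)C(C)(C)C)cc(O[Si](C)(C)C(C)(C)C)cc1OCc1cc(CC=C(C)C)c(O[Si](C)(C)C(C)(C)C)c(CC=C(C)C)c1 | intermediate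
12 | (2S)-5,7-bis(tert-butyldimethylsilyloxy)-2-[4-(tert-butyldimethylsilyloxy)-3,5-bis(3-methylbut-2-en-1-yl)phenyl]chroman-4-one | CC(C)=CCc1cc([C@H]2Oc3cc(O[Si](C)(C)C(C)(C)C)cc(O[Si](C)(C)C(C)(C)C)c3C(=O)C2)cc(CC=C(C)C)c1O[Si](C)(C)C(C)(C)C | intermediate
13 | potassium (2S)-5,7-bis(tert-butyldimethylsilyloxy)-2-[4-(tert-butyldimethylsilyloxy)-3,5-bis(3-methylbut-2-en-1-yl)phenyl]-2H-chromen-4-olate | CC(C)=CCc1cc([C@H]2Oc3cc(O[Si](C)(C)C(C)(C)C)cc(O[Si](C)(C)C(C)(C)C)c3C([O-])=C2)cc(CC=C(C)C)c1O[Si](C)(C)C(C)(C)C.[K+] | intermediate (not isolated)
14 | (2R,3R)-5,7-bis(tert-butyldimethylsilyloxy)-2-[4-(tert-butyldimethylsilyloxy)-3,5-bis(3-methylbut-2-en-1-yl)phenyl]-3-hydroxychroman-4-one | CC(C)=CCc1cc([C@H]2Oc3cc(O[Si](C)(C)C(C)(C)C)cc(O[Si](C)(C)C(C)(C)C)c3C(=O)[C@@H]2O)cc(CC=C(C)C)c1O[Si](C)(C)C(C)(C)C | intermediate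
15 | cathayanon H, (2R,3R)-3,5,7-trihydroxy-2-[4-hydroxy-3,5-bis(3-methylbut-2-en-1-yl)phenyl]chroman-4-one | CC(C)=CCc1cc([C@H]2Oc3cc(O)cc(O)c3C(=O)[C@@H]2O)cc(CC=C(C)C)c1O | target

## Step count and risks

Total: 9 steps. Longest linear sequence: 8 steps (steps 1, 2, 3, 5, 6, 7, 8, 9 from 4-hydroxybenzaldehyde); step 4 is a one-step branch from 2,4,6-trihydroxyacetophenone.

**Step 7 (key step).** Two things are most likely to go wrong. The carbene may be diverted through oxonium ylide formation at O1 followed by [1,2]-benzyl shift, and the two enantiotopic C2–H bonds may be poorly discriminated. Both follow from the high reactivity of an acceptor-only carbene from a terminal diazoketone, which reacts through an early transition state, and from a very electron-rich benzylic position that pushes the insertion towards a stepwise hydride transfer. Crystallisation of 12, 14 or 15 may raise the enantiomeric purity, but that is only a refinement.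

The fallback separates ring closure from enantiocontrol. It sets out from 11 and comes back at 12. Diazoketone 11 is cyclised with an achiral dirhodium carboxylate chosen for chemoselectivity alone, for instance Rh2(O2CCPh3)4 (dirhodium tetrakis(triphenylacetate)), to give racemic 5,7-bis(tert-butyldimethylsilyloxy)-2-[4-(tert-butyldimethylsilyloxy)-3,5-bis(3-methylbut-2-en-1-yl)phenyl]chroman-4-one F1. This is then subjected to a Noyori-type asymmetric transfer hydrogenation under kinetic resolution conditions (RuCl(p-cymene)[(R,R)-TsDPEN], HCO2H–Et3N, EtOAc, rt; the ligand enantiomer is chosen so that the 2R ketone is the fast-reacting one). The unwanted enantiomer should be reduced to (2R,4R)-5,7-bis(tert-butyldimethylsilyloxy)-2-[4-(tert-butyldimethylsilyloxy)-3,5-bis(3-methylbut-2-en-1-yl)phenyl]chroman-4-ol F2, which is separated by chromatography from the unreacted 2S ketone 12. The price is that at most half of the material can be carried forward.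

**Step 8.** The likely failures are silyl transfer from the C5 oxygen to the neighbouring enolate oxygen of 13 (the two oxygens are peri and a phenoxide is a far weaker base than the enolate), and β-elimination of the O1 aryloxide to the chalcone with loss of C2.

The fallback avoids the free enolate. It sets out from 12 and comes back at 14. Soft enolisation (Me3SiOTf, Et3N, CH2Cl2, 0 °C) gives (2S)-5,7-bis(tert-butyldimethylsilyloxy)-2-[4-(tert-butyldimethylsilyloxy)-3,5-bis(3-methylbut-2-en-1-yl)phenyl]-4-(trimethylsilyloxy)-2H-chromene F3. Rubottom oxidation with one equivalent of dimethyldioxirane at −78 °C, anti to the C2 aryl group, gives (2R,3R)-5,7-bis(tert-butyldimethylsilyloxy)-2-[4-(tert-butyldimethylsilyloxy)-3,5-bis(3-methylbut-2-en-1-yl)phenyl]-3-(trimethylsilyloxy)chroman-4-one F4. Citric acid in methanol removes the trimethylsilyl group to give 14. The selectivity over the prenyl alkenes rests on the silyl enol ether being the most electron-rich alkene and on limiting the oxidant to one equivalent.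

**Step 5.** The likely failures are C-benzylation of the very nucleophilic ring A by an ionised para-silyloxybenzyl oxyphosphonium species, and sluggish reaction of the chelated, flanked phenol.

The fallback switches from redox condensation to phenoxide alkylation. It sets out from 5 and comes back at 8. An Appel reaction (CBr4, PPh3, CH2Cl2, 0 °C) converts 5 into 4-(tert-butyldimethylsilyloxy)-3,5-bis(3-methylbut-2-en-1-yl)benzyl bromide F5, which is used at once to alkylate phenol 7 in a Williamson ether synthesis under mild heterogeneous conditions (K2CO3, dry acetone, rt), giving 8.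

**Step 1.** The likely failures are O-alkylation and arrest at the mono-prenyl stage, because the formyl group lowers the nucleophilicity of the ring, while hydrolysis of the bromide competes in water.

The fallback builds the two side chains by rearrangement and metathesis. It sets out from 1 and comes back at 3. O-Allylation (allyl bromide, K2CO3, acetone) gives 4-(allyloxy)benzaldehyde F6. Thermal Claisen rearrangement (N,N-diethylaniline, about 200 °C) gives 3-allyl-4-hydroxybenzaldehyde F7. A second allylation gives 3-allyl-4-(allyloxy)benzaldehyde F8, and a second Claisen rearrangement gives 3,5-diallyl-4-hydroxybenzaldehyde F9. Twofold olefin cross-metathesis with 2-methylbut-2-ene (second-generation Grubbs catalyst, RuCl2(=CHPh)(PCy3)(H2IMes), CH2Cl2, rt) converts both allyl groups into prenyl groups and gives 3.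

## Further compounds

F1 | step 7 | racemic 5,7-bis(tert-butyldimethylsilyloxy)-2-[4-(tert-butyldimethylsilyloxy)-3,5-bis(3-methylbut-2-en-1-yl)phenyl]chroman-4-one | CC(C)=CCc1cc(C2Oc3cc(O[Si](C)(C)C(C)(C)C)cc(O[Si](C)(C)C(C)(C)C)c3C(=O)C2)cc(CC=C(C)C)c1O[Si](C)(C)C(C)(C)C
F2 | step 7 | (2R,4R)-5,7-bis(tert-butyldimethylsilyloxy)-2-[4-(tert-butyldimethylsilyloxy)-3,5-bis(3-methylbut-2-en-1-yl)phenyl]chroman-4-ol | CC(C)=CCc1cc([C@@H]2Oc3cc(O[Si](C)(C)C(C)(C)C)cc(O[Si](C)(C)C(C)(C)C)c3[C@H](O)C2)cc(CC=C(C)C)c1O[Si](C)(C)C(C)(C)C
F3 | step 8 | (2S)-5,7-bis(tert-butyldimethylsilyloxy)-2-[4-(tert-butyldimethylsilyloxy)-3,5-bis(3-methylbut-2-en-1-yl)phenyl]-4-(trimethylsilyloxy)-2H-chromene | CC(C)=CCc1cc([C@H]2Oc3cc(O[Si](C)(C)C(C)(C)C)cc(O[Si](C)(C)C(C)(C)C)c3C(O[Si](C)(C)C)=C2)cc(CC=C(C)C)c1O[Si](C)(C)C(C)(C)C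
F4 | step 8 | (2R,3R)-5,7-bis(tert-butyldimethylsilyloxy)-2-[4-(tert-butyldimethylsilyloxy)-3,5-bis(3-methylbut-2-en-1-yl)phenyl]-3-(trimethylsilyloxy)chroman-4-one | CC(C)=CCc1cc([C@H]2Oc3cc(O[Si](C)(C)C(C)(C)C)cc(O[Si](C)(C)C(C)(C)C)c3C(=O)[C@@H]2O[Si](C)(C)C)cc(CC=C(C)C)c1O[Si](C)(C)C(C)(C)C
F5 | step 5 | 4-(tert-butyldimethylsilyloxy)-3,5-bis(3-methylbut-2-en-1-yl)benzyl bromide | BrCc1cc(CC=C(C)C)c(O[Si](C)(C)C(C)(C)C)c(CC=C(C)C)c1
F6 | step 1 | 4-(allyloxy)benzaldehyde | C=CCOc1ccc(C=O)cc1
F7 | step 1 | 3-allyl-4-hydroxybenzaldehyde | C=CCc1cc(C=O)ccc1O
F8 | step 1 | 3-allyl-4-(allyloxy)benzaldehyde | C=CCOc1ccc(C=O)cc1CC=C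
F9 | step 1 | 3,5-diallyl-4-hydroxybenzaldehyde | C=CCc1cc(C=O)cc(CC=C)c1O
A1 | alternative 1 | (2R,3R)-3',5'-dibromoaromadendrin, (2R,3R)-2-(3,5-dibromo-4-hydroxyphenyl)-3,5,7-trihydroxychroman-4-one | Oc1c(Br)cc([C@H]2Oc3cc(O)cc(O)c3C(=O)[C@@H]2O)cc1Br
A2 | alternative 1 | D-tyrosine | N[C@H](Cc1ccc(O)cc1)C(=O)O
A3 | alternative 1 | (2R)-3-(3,5-dibromo-4-hydroxyphenyl)-2-hydroxy-1-(2,4,6-trihydroxyphenyl)propan-1-one | O=C([C@@H](Cc1cc(Br)c(O)c(Br)c1)O)c1c(O)cc(O)cc1O
A4 | alternative 1 | (2R)-3-(3,5-dibromo-4-oxocyclohexa-2,5-dien-1-ylidene)-2-hydroxy-1-(2,4,6-trihydroxyphenyl)propan-1-one (para-quinone methide) | O=C1C(Br)=CC(=C[C@@H](O)C(=O)c2c(O)cc(O)cc2O)C=C1Br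
A5 | alternative 2 | 4-hydroxy-3,5-bis(3-methylbut-2-en-1-yl)benzaldehyde (identical with 3) | O=Cc1cc(CC=C(C)C)c(O)c(CC=C(C)C)c1
A6 | alternative 2 | 2,10-dimethylundeca-2,9-dien-6-one | CC(C)=CCCC(=O)CCC=C(C)C
A7 | alternative 2 | triformylmethane (methanetricarbaldehyde) | O=CC(C=O)C=O
A8 | alternative 3 | 3,4'-bis(methoxymethyl) ether of cathayanon H | CC(C)=CCc1cc([C@H]2Oc3cc(O)cc(O)c3C(=O)[C@@H]2OCOC)cc(CC=C(C)C)c1OCOC
A9 | alternative 3 | methyl 4-{(2R,3R)-3-(methoxymethoxy)-2-[4-(methoxymethoxy)-3,5-bis(3-methylbut-2-en-1-yl)phenyl]-4-oxo-3,4-dihydro-2H-pyran-6-yl}-3-oxobutanoate | CC(C)=CCc1cc([C@H]2OC(CC(=O)CC(=O)OC)=CC(=O)[C@@H]2OCOC)cc(CC=C(C)C)c1OCOC
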